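## Structural features

The target is a cis-fused 1,4,4a,5,8,8a-hexahydronaphthalene; the locants C1–C8a of its core are used for every bicyclic compound below. Ring A is a cyclohex-2-ene with methyl esters at C1 and C4 and a hexadecyl chain on the C2=C3 alkene. Ring B is a cyclohex-2-enone with the ketone at C5, a methyl ester at C6, the second hexadecyl chain at C7 and a methylene at C8. The stereocentres C4, C4a, C8a and C1 are contiguous: H4, H4a and H8a share one face, so the C4 ester sits on the concave face cis to C5, while the C1 ester sits on the convex face, trans to C8. Ring B is an alkylidene β-keto ester, a strong Michael acceptor whose C4a hydrogen is acidic, so base can destroy the cis fusion. Both ring A esters are β,γ-unsaturated with allylic α-hydrogens, which invites epimerisation and migration of the alkene into conjugation; a C5 hydroxyl, wherever it appears, is cis to the C4 carboxyl carbon and can close a γ-lactone. The real difficulty is the opposite facial demand at C1 and C4 in a molecule that tolerates little base, not the carbon skeleton. The key step exploits ring B: its C6=C7 alkene lies between C5 and C8, the retron of a [4+2] cycloaddition across C4a–C8a of a ring A quinone with carbonyls at C1 and C4.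

## Logic of the disconnections

25 to 22. The O–CH3 bond of the C4 ester and the oxidation levels at C5 and at the C4 carbon are set last (25 from 24, 24 from 23, 23 from 22). The alkylidene β-keto ester is the most sensitive part, and a free C5 hydroxyl beside a C4 carboxyl derivative would lactonise, so the C4 carbon stays at the alcohol level until both hydroxyls are oxidised together. The gain is that no skeletal bond is made after 22. The demand is a double oxidation without lactol formation or epimerisation at C4 and C4a.

22 to 19. Removing the silyl group (22 from 21) and cutting the C4–H and CH2–O bonds leads to 19. The C4 carbon substituent must lie on the concave face, which is what delivery of hydrogen to an exocyclic C4 methylene from the open convex face produces. The gain is that C4 becomes trigonal. The demand is attack at the 1,1-disubstituted terminus of the diene only, with the face controlled by C4a and its C5 substituent.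

19 to 18. The exocyclic alkene is cut back to the C4 carbonyl of 18, the oxygen that the quinone brought in. The demand is a non-basic methylenation, because C1–H of 18 is vinylogously acidic.

18 to 16. The C1–CO2Me bond is cut, leading through 17 to 16. Treating both quinone carbonyls alike would put both ester carbons on the concave face, since hydrogen always arrives from the convex side; correcting C1 afterwards with base would also endanger C4 and the alkene position. In 18, however, C1–H is γ to the C4 enone and α to the ester, so mild base equilibrates this centre alone, and the same isomerisation places the alkene at C2=C3. The gain is that the C1 stereocentre and the alkene position reduce to a C1=C2 enol derivative. The demand is that the convex-face epimer is the more stable one and that base does not expel the C5 silyloxy group.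

16 to 14. Removing the triflyl group and the C3 hydrogen leads through 15 to 14. Conjugate hydride addition at the unsubstituted C3 gives the C1 enolate regiospecifically, which tells the two carbonyls apart without protecting groups. The demand is 1,4- over 1,2-reduction and trapping before proton transfer.

14 to 5 and 13. Cutting C4a–C5 and C8–C8a removes ring B and three stereocentres at once and leaves two achiral components. The demand is site, regio, endo and facial selectivity in one catalytic step.

13 to 2 and 6. The O–Si bond (13 from 11 through 12), the C5–C6 bond (11 from 9 through 10), the ester methyl (9 from 8) and the C7–chain bond (8 from 2 and 6 through 7) are cut in turn. The demand is that the 1,1-disubstituted alkene stays out of conjugation and that the silyloxy group ends up trans to the alkenyl carbon.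

5 to 1 and 2. The quinone oxygens are traced to methyl ethers (5 from 4) and the aryl–chain bond is cut (4 from 1 and 2 through 3). The symmetry of 1 makes the regiochemistry trivial.

## Other disconnections considered

Alternative 1: The cut is C4–C4a through a [3,3] shift. Heating a 2-alkenyl-3,4-dihydro-2H-pyran would break the O–C bond at its allylic carbon and form C4–C4a through a ring-enforced boat, giving the ring A aldehyde A1. Ring B would follow by adding the C6 ester carbon to the aldehyde, oxidation, release of the C7 ketone and an intramolecular Knoevenagel closure.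
- In favour: chirality transfer is concerted, both ring A esters are already at the ester level, and C1 is not left to an equilibrium. On these three points it is better than the chosen plan.
- Against: the dihydropyran needs three stereocentres, one of them a fully substituted oxygen-bearing carbon, with no obvious catalytic asymmetric entry. The rearrangement needs heat beside β,γ-unsaturated esters, and the C4a aldehyde it delivers is epimerisable.
- Comparison: mechanistically it is the equal or the better for the relative configuration of ring A. Structurally it postpones the tetrasubstituted enone, and with four to five operations still needed for ring B it is unlikely to be shorter.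

Alternative 2: The cuts are C1–C2 and C4a–C8a, an intramolecular Diels–Alder reaction with ring B as the tether. On heating, an (E)-enoate (C1=C8a) would add to a 2-methoxycarbonyl diene (C2 to C4a) and give the cis-fused bicycle A2.
- In favour: two rings and four stereocentres form in one thermal step without a metal. The dienophile geometry fixes the C1 ester trans to C8, the centre the chosen plan must equilibrate, so here the alternative is better.
- Against: both partners are electron-poor, so high temperature and diene dimerisation are to be expected. The fusion and the absolute configuration rest on a single C5 silyloxy centre. A2 has its ring A alkene at C3=C4, an extra C2 stereocentre and no C6 ester, so a deconjugative alkene shift and a carboxylation at a hindered enone α-carbon would follow.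
- Comparison: the key step itself is more economical, but the corrections afterwards probably cancel the gain, and absolute control is weaker than with a chiral catalyst.

Alternative 3: The cuts are C5–C6 and the C7–chain bond. A hexadecyl cuprate would add to a C6–C7 alkynoate, and the allenolate would close onto a C5 aldehyde to give the C5 carbinol A3.
- In favour: the second chain enters late and convergently, the tetrasubstituted alkene is fixed by the ring, and A3 is one oxidation from the target. This is a shorter and gentler endgame than the chosen one.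
- Against: all four stereocentres must already sit in a ring A aldehyde with two epimerisable esters, which then meets a basic organocopper reagent. The stereochemical problem is moved upstream, not solved.
- Comparison: the endgame is better, the front end is undefined. Its length depends on how the ring A aldehyde is made, for which alternative 1 would be the natural source; the chosen plan has a defined catalytic asymmetric entry.

Key step: step 7

Remarks before the steps

- Correction: the diene that reacts has its silyloxy group trans to the alkenyl carbon C7 and cis to the ester. Because CO2Me outranks the alkenyl carbon, that isomer is Z, not E. The E isomer would hold the silyloxy group inside the s-cis diene and is not the reactive partner. The precursor is improved accordingly: it is formed through a chelated sodium enolate, which should give the Z isomer directly.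
- Redesign after the key step: the two quinone carbonyls are not homologated by the same method. C1 is set thermodynamically through a vinylogous β-keto ester, C4 kinetically by hydroboration.
- Assumption: the facial sense of the (S)-diphenylprolinol-derived oxazaborolidinium ion is taken from the α-C–H···O pre-transition-state model; if the antipode were favoured, the (R)-catalyst would be used with nothing else changed.

## Steps

Step 1
Reactants: 1 1,4-dimethoxybenzene; 2 1-bromohexadecane
Product: 4 2-hexadecyl-1,4-dimethoxybenzene, via (2,5-dimethoxyphenyl)lithium 3 (not isolated)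
Conditions: n-BuLi, TMEDA, THF, 0 °C; then 2, 0 °C → rt
Reagents that add atoms: none
Why: Directed ortho-lithiation followed by SN2 alkylation of the aryllithium by the primary bromide; the four ring positions of 1 are equivalent, so only one product can form.

Step 2
Reactants: 4 2-hexadecyl-1,4-dimethoxybenzene
Product: 5 2-hexadecyl-1,4-benzoquinone
Conditions: (NH4)2Ce(NO3)6, MeCN/H2O, 0 °C
Reagents that add atoms: water, O
Why: Oxidative demethylation of a hydroquinone dimethyl ether by tetravalent cerium (two one-electron oxidations, water adds to the arene radical cation, methanol leaves); the saturated chain is inert.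

Step 3
Reactants: 2 1-bromohexadecane; 6 diketene (4-methylideneoxetan-2-one)
Product: 8 3-methylidenenonadecanoic acid, via hexadecylmagnesium bromide 7 (not isolated)
Conditions: Mg, THF, 40 °C; then 6, NiCl2 (5 mol %), THF, 0 °C; aq. HCl
Reagents that add atoms: none
Why: Nickel-catalysed cross-coupling of the Grignard reagent at the vinylic C–O bond of diketene opens the lactone to the magnesium salt of the 3-methylidene acid; the catalyst diverts the reagent from the acyl carbon.

Step 4
Reactants: 8 3-methylidenenonadecanoic acid
Product: 9 methyl 3-methylidenenonadecanoate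
Conditions: TMSCHN2, toluene/MeOH, 0 °C → rt
Reagents that add atoms: (trimethylsilyl)diazomethane, C[Si](C)(C)C=[N+]=[N-]
Why: O-Methylation of the acid by the diazoalkane under neutral conditions, which leaves the 1,1-disubstituted alkene out of conjugation.

Step 5
Reactants: 9 methyl 3-methylidenenonadecanoate
Product: 11 methyl (2Z)-2-(hydroxymethylidene)-3-methylidenenonadecanoate, via lithium 1-methoxy-3-methylidenenonadec-1-en-1-olate 10 (not isolated)
Conditions: LiN(SiMe3)2 (2.2 equiv), THF, −78 °C; HCO2Me, −78 → 0 °C; aq. NH4Cl
Reagents that add atoms: methyl formate, COC=O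
Why: Crossed Claisen condensation: the dienolate of the β,γ-unsaturated ester is formylated at the α-carbon, the second equivalent of base stores the product as its chelated enolate, and protonation gives the hydrogen-bonded (Z)-enol.

Step 6
Reactants: 11 methyl (2Z)-2-(hydroxymethylidene)-3-methylidenenonadecanoate
Product: 13 methyl (2Z)-2-{[tert-butyl(dimethyl)silyl]oxymethylidene}-3-methylidenenonadecanoate, via sodium (1Z)-2-(methoxycarbonyl)-3-methylidenenonadec-1-en-1-olate 12 (not isolated)
Conditions: NaH, THF, 0 °C; TBSCl, 0 °C → rt
Reagents that add atoms: tert-butyldimethylsilyl chloride, CC(C)(C)[Si](C)(C)Cl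
Why: O-Silylation of the chelated sodium enolate of a β-formyl ester; the sodium ion bridges the two oxygens, which keeps the enolate oxygen cis to the ester, so the silyloxy group ends up outside the s-cis diene (Z).

Step 7
Reactants: 5 2-hexadecyl-1,4-benzoquinone; 13 methyl (2Z)-2-{[tert-butyl(dimethyl)silyl]oxymethylidene}-3-methylidenenonadecanoate
Product: 14 methyl (4aR,5R,8aR)-5-[(tert-butyldimethylsilyl)oxy]-2,7-dihexadecyl-1,4-dioxo-1,4,4a,5,8,8a-hexahydronaphthalene-6-carboxylate
Conditions: (S)-B-(o-tolyl)oxazaborolidine from (S)-diphenylprolinol, HNTf2 (20 mol % each), CH2Cl2, −78 → −40 °C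
Reagents that add atoms: none
Why: The protonated oxazaborolidine binds the more Lewis-basic C4 carbonyl of 5 (vinylogous to the C2 alkyl group) through the lone pair syn to C4a–H, helped by a C4a–H···O contact to the catalyst oxygen, and so activates only the unsubstituted C4a=C8a bond; 13 then adds in a concerted but asynchronous endo [4+2] cycloaddition, the closest known type being the oxazaborolidinium-catalysed Diels–Alder reaction of 2-substituted 1,4-benzoquinones with silyloxy dienes. Ring B closes in the suprafacial six-membered mode of a normal-demand Diels–Alder reaction, C8–C8a forming ahead of C4a–C5, which fixes the cis fusion. C4a and C8a are controlled by the catalyst: the phenyl group on the same side as the bound quinone lies under the C4a=C8a bond, so the diene reaches only the opposite face, which corresponds to (4aR,8aR). C5 is controlled by the diene geometry together with the endo approach: the outward silyloxy group of the (Z)-diene ends up cis to C4, so H5 is cis to H4a and H8a. Regioselectivity is required and comes from two matched effects: C8 is the nucleophilic terminus of 13 (oxygen and C7-alkyl donation, with the ester on the nodal carbon of the developing allyl cation) and C8a is the β-carbon of the coordinated C4 enone. Site selectivity for C4a=C8a over C2=C3 follows from the alkyl group on the latter and from the binding mode. Low temperature and the absence of base keep 14 from enolising to the hydroquinone or losing silanol.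

Step 8
Reactants: 14 methyl (4aR,5R,8aR)-5-[(tert-butyldimethylsilyl)oxy]-2,7-dihexadecyl-1,4-dioxo-1,4,4a,5,8,8a-hexahydronaphthalene-6-carboxylate
Product: 16 methyl (4aR,5R,8aR)-5-[(tert-butyldimethylsilyl)oxy]-2,7-dihexadecyl-4-oxo-1-(trifluoromethanesulfonyloxy)-3,4,4a,5,8,8a-hexahydronaphthalene-6-carboxylate, via C1 potassium enolate of the 2,3-dihydro adduct 15 (not isolated)
Conditions: K[(s-Bu)3BH], THF, −78 °C; then N-(5-chloro-2-pyridyl)triflimide, −78 → 0 °C
Reagents that add atoms: N-(5-chloropyridin-2-yl)bis(trifluoromethanesulfonyl)imide, O=S(=O)(N(c1ccc(Cl)cn1)S(=O)(=O)C(F)(F)F)C(F)(F)F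
Why: Conjugate reduction of the ene-dione by a hindered borohydride at the unsubstituted C3 (C2 carries the chain) gives the C1 enolate regiospecifically, and O-triflation in the cold traps it before proton transfer; this is the known reductive triflation of enones and it tells the two carbonyls apart.

Step 9
Reactants: 16 methyl (4aR,5R,8aR)-5-[(tert-butyldimethylsilyl)oxy]-2,7-dihexadecyl-4-oxo-1-(trifluoromethanesulfonyloxy)-3,4,4a,5,8,8a-hexahydronaphthalene-6-carboxylate
Product: 18 dimethyl (1S,4aR,5R,8aR)-5-[(tert-butyldimethylsilyl)oxy]-2,7-dihexadecyl-4-oxo-1,4,4a,5,8,8a-hexahydronaphthalene-1,6-dicarboxylate, via tetrasubstituted C1=C2 enoate 17 (not isolated)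
Conditions: Pd(OAc)2 (5 mol %), dppp, CO (1 atm), MeOH, Et3N, DMF, 50 °C; then DBU (0.2 equiv), rt
Reagents that add atoms: carbon monoxide, [C-]#[O+]; methanol, CO
Why: Palladium-catalysed methoxycarbonylation of the enol triflate gives 17, whose C3 hydrogens are α to the ketone and γ to the ester, so base moves the alkene into conjugation with C4=O (the arrangement of Hagemann's ester), which places it at C2=C3. The new C1 centre is doubly activated and equilibrates to the more stable epimer, with the ester on the convex face, because the other epimer suffers a syn-axial clash with C5 or allylic strain with the C2 chain.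

Step 10
Reactants: 18 dimethyl (1S,4aR,5R,8aR)-5-[(tert-butyldimethylsilyl)oxy]-2,7-dihexadecyl-4-oxo-1,4,4a,5,8,8a-hexahydronaphthalene-1,6-dicarboxylate
Product: 19 dimethyl (1S,4aS,5R,8aR)-5-[(tert-butyldimethylsilyl)oxy]-2,7-dihexadecyl-4-methylidene-1,4,4a,5,8,8a-hexahydronaphthalene-1,6-dicarboxylate
Conditions: Zn, CH2Br2, TiCl4, THF/CH2Cl2, 0 °C → rt
Reagents that add atoms: dibromomethane, BrCBr
Why: Takai–Lombardo methylenation with a non-basic titanium–zinc methylene reagent, which converts enolisable ketones and enones without deprotonating the acidic C1–H and leaves esters untouched.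

Step 11
Reactants: 19 dimethyl (1S,4aS,5R,8aR)-5-[(tert-butyldimethylsilyl)oxy]-2,7-dihexadecyl-4-methylidene-1,4,4a,5,8,8a-hexahydronaphthalene-1,6-dicarboxylate
Product: 21 dimethyl (1S,4R,4aS,5R,8aR)-5-[(tert-butyldimethylsilyl)oxy]-2,7-dihexadecyl-4-(hydroxymethyl)-1,4,4a,5,8,8a-hexahydronaphthalene-1,6-dicarboxylate, via B-alkyl-9-borabicyclo[3.3.1]nonane adduct 20 (not isolated)
Conditions: 9-BBN, THF, 0 °C → rt; then NaBO3·4H2O, THF/H2O, rt
Reagents that add atoms: sodium perborate, [Na+].[Na+].O[B-]1(O)OO[B-](O)(O)OO1
Why: Hydroboration–oxidation; the bulky borane takes only the 1,1-disubstituted terminus of the diene and spares the trisubstituted and tetrasubstituted alkenes and the esters. Boron and hydrogen add from the convex face, anti to C5 and its silyloxy group, so H4 becomes cis to H4a and the hydroxymethyl group lies on the concave face (4R).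

Step 12
Reactants: 21 dimethyl (1S,4R,4aS,5R,8aR)-5-[(tert-butyldimethylsilyl)oxy]-2,7-dihexadecyl-4-(hydroxymethyl)-1,4,4a,5,8,8a-hexahydronaphthalene-1,6-dicarboxylate
Product: 22 dimethyl (1S,4R,4aS,5R,8aR)-2,7-dihexadecyl-5-hydroxy-4-(hydroxymethyl)-1,4,4a,5,8,8a-hexahydronaphthalene-1,6-dicarboxylate
Conditions: HF·pyridine, pyridine, THF, 0 °C → rt
Reagents that add atoms: none
Why: Fluoride-mediated cleavage of the secondary silyl ether under buffered, non-basic conditions; with the C4 carbon still at the alcohol level the diol cannot lactonise.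

Step 13
Reactants: 22 dimethyl (1S,4R,4aS,5R,8aR)-2,7-dihexadecyl-5-hydroxy-4-(hydroxymethyl)-1,4,4a,5,8,8a-hexahydronaphthalene-1,6-dicarboxylate
Product: 23 dimethyl (1S,4R,4aS,8aR)-4-formyl-2,7-dihexadecyl-5-oxo-1,4,4a,5,8,8a-hexahydronaphthalene-1,6-dicarboxylate
Conditions: (COCl)2, DMSO, CH2Cl2, −78 °C; i-Pr2NEt, −78 → −30 °C
Reagents that add atoms: none
Why: Swern oxidation of both alcohols; both are converted into alkoxysulfonium ions before any base is added, so the aldehyde never meets a free C5 hydroxyl and no lactol forms, and the hindered amine at low temperature should spare the C4 and C4a hydrogens.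

Step 14
Reactants: 23 dimethyl (1S,4R,4aS,8aR)-4-formyl-2,7-dihexadecyl-5-oxo-1,4,4a,5,8,8a-hexahydronaphthalene-1,6-dicarboxylate
Product: 24 (1S,4R,4aS,8aR)-2,7-dihexadecyl-1,6-bis(methoxycarbonyl)-5-oxo-1,4,4a,5,8,8a-hexahydronaphthalene-4-carboxylic acid
Conditions: NaClO2, NaH2PO4, 2-methyl-2-butene, t-BuOH/H2O, 0 °C
Reagents that add atoms: sodium chlorite, [Na+].[O-]Cl=O
Why: Pinnick oxidation of the aldehyde at about pH 4 with an alkene scavenger for hypochlorous acid; the conditions are too weakly acidic and non-basic to epimerise C4 or C4a or to touch the enone.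

Step 15
Reactants: 24 (1S,4R,4aS,8aR)-2,7-dihexadecyl-1,6-bis(methoxycarbonyl)-5-oxo-1,4,4a,5,8,8a-hexahydronaphthalene-4-carboxylic acid
Product: 25 trimethyl (1S,4R,4aS,8aR)-2,7-dihexadecyl-5-oxo-1,4,4a,5,8,8a-hexahydronaphthalene-1,4,6-tricarboxylate
Conditions: TMSCHN2 (1.1 equiv), toluene/MeOH, 0 °C
Reagents that add atoms: (trimethylsilyl)diazomethane, C[Si](C)(C)C=[N+]=[N-]
Why: Neutral O-methylation of the acid, fast at 0 °C, so the hindered tetrasubstituted enone and the epimerisable centres are not exposed to base.

## Compound list

1 | 1,4-dimethoxybenzene | COc1ccc(OC)cc1 | starting material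
2 | 1-bromohexadecane | CCCCCCCCCCCCCCCCBr | starting material
3 | (2,5-dimethoxyphenyl)lithium | [Li]c1cc(OC)ccc1OC | intermediate
4 | 2-hexadecyl-1,4-dimethoxybenzene | CCCCCCCCCCCCCCCCc1cc(OC)ccc1OC | intermediate
5 | 2-hexadecyl-1,4-benzoquinone | CCCCCCCCCCCCCCCCC1=CC(=O)C=CC1=O | intermediate
6 | diketene (4-methylideneoxetan-2-one) | C=C1CC(=O)O1 | starting material
7 | hexadecylmagnesium bromide | CCCCCCCCCCCCCCCC[Mg]Br | intermediate
8 | 3-methylidenenonadecanoic acid | C=C(CCCCCCCCCCCCCCCC)CC(=O)O | intermediate
9 | methyl 3-methylidenenonadecanoate | C=C(CCCCCCCCCCCCCCCC)CC(=O)OC | intermediate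
10 | lithium 1-methoxy-3-methylidenenonadec-1-en-1-olate (dienolate of 9) | C=C(CCCCCCCCCCCCCCCC)C=C(OC)O[Li] | intermediate
11 | methyl (2Z)-2-(hydroxymethylidene)-3-methylidenenonadecanoate (enol of the α-formyl ester, OH cis to the ester) | C=C(CCCCCCCCCCCCCCCC)/C(C(=O)OC)=C/O | intermediate
12 | sodium (1Z)-2-(methoxycarbonyl)-3-methylidenenonadec-1-en-1-olate | C=C(CCCCCCCCCCCCCCCC)/C(C(=O)OC)=C/O[Na] | intermediate
13 | methyl (2Z)-2-{[tert-butyl(dimethyl)silyl]oxymethylidene}-3-methylidenenonadecanoate (silyloxy group trans to the alkenyl carbon) | C=C(CCCCCCCCCCCCCCCC)/C(C(=O)OC)=C/O[Si](C)(C)C(C)(C)C | intermediate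
14 | methyl (4aR,5R,8aR)-5-[(tert-butyldimethylsilyl)oxy]-2,7-dihexadecyl-1,4-dioxo-1,4,4a,5,8,8a-hexahydronaphthalene-6-carboxylate (cis-fused; H4a, H5 and H8a on one face) | CCCCCCCCCCCCCCCCC1=CC(=O)[C@H]2[C@@H](O[Si](C)(C)C(C)(C)C)C(C(=O)OC)=C(CCCCCCCCCCCCCCCC)C[C@H]2C1=O | intermediate
15 | potassium enolate at C1 (C1=C2, O–K on C1; C3 is CH2, C4 ketone kept) of the 2,3-dihydro derivative of 14, configuration as in 14 | CCCCCCCCCCCCCCCCC=1CC(=O)[C@H]2[C@@H](O[Si](C)(C)C(C)(C)C)C(C(=O)OC)=C(CCCCCCCCCCCCCCCC)C[C@H]2C=1O[K] | intermediate
16 | methyl (4aR,5R,8aR)-5-[(tert-butyldimethylsilyl)oxy]-2,7-dihexadecyl-4-oxo-1-(trifluoromethanesulfonyloxy)-3,4,4a,5,8,8a-hexahydronaphthalene-6-carboxylate (C1=C2 enol triflate) | CCCCCCCCCCCCCCCCC=1CC(=O)[C@H]2[C@@H](O[Si](C)(C)C(C)(C)C)C(C(=O)OC)=C(CCCCCCCCCCCCCCCC)C[C@H]2C=1OS(=O)(=O)C(F)(F)F | intermediate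
17 | dimethyl (4aR,5R,8aR)-5-[(tert-butyldimethylsilyl)oxy]-2,7-dihexadecyl-4-oxo-3,4,4a,5,8,8a-hexahydronaphthalene-1,6-dicarboxylate (C1=C2 enoate) | CCCCCCCCCCCCCCCCC=1CC(=O)[C@H]2[C@@H](O[Si](C)(C)C(C)(C)C)C(C(=O)OC)=C(CCCCCCCCCCCCCCCC)C[C@H]2C=1C(=O)OC | intermediate
18 | dimethyl (1S,4aR,5R,8aR)-5-[(tert-butyldimethylsilyl)oxy]-2,7-dihexadecyl-4-oxo-1,4,4a,5,8,8a-hexahydronaphthalene-1,6-dicarboxylate (C2=C3 enone; C1 ester cis to H8a) | CCCCCCCCCCCCCCCCC1=CC(=O)[C@H]2[C@@H](O[Si](C)(C)C(C)(C)C)C(C(=O)OC)=C(CCCCCCCCCCCCCCCC)C[C@H]2[C@@H]1C(=O)OC | intermediate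
19 | dimethyl (1S,4aS,5R,8aR)-5-[(tert-butyldimethylsilyl)oxy]-2,7-dihexadecyl-4-methylidene-1,4,4a,5,8,8a-hexahydronaphthalene-1,6-dicarboxylate (same spatial arrangement as 18) | CCCCCCCCCCCCCCCCC1=CC(=C)[C@H]2[C@@H](O[Si](C)(C)C(C)(C)C)C(C(=O)OC)=C(CCCCCCCCCCCCCCCC)C[C@H]2[C@@H]1C(=O)OC | intermediate
20 | 9-[(ring C4)-methyl]-9-borabicyclo[3.3.1]nonane adduct of 19 (CH2–B on C4, configuration as in 21) | CCCCCCCCCCCCCCCCC1=C[C@@H](CB3C4CCCC3CCC4)[C@H]2[C@@H](O[Si](C)(C)C(C)(C)C)C(C(=O)OC)=C(CCCCCCCCCCCCCCCC)C[C@H]2[C@@H]1C(=O)OC | intermediate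
21 | dimethyl (1S,4R,4aS,5R,8aR)-5-[(tert-butyldimethylsilyl)oxy]-2,7-dihexadecyl-4-(hydroxymethyl)-1,4,4a,5,8,8a-hexahydronaphthalene-1,6-dicarboxylate (H4, H4a, H8a cis; CH2OH cis to C5) | CCCCCCCCCCCCCCCCC1=C[C@@H](CO)[C@H]2[C@@H](O[Si](C)(C)C(C)(C)C)C(C(=O)OC)=C(CCCCCCCCCCCCCCCC)C[C@H]2[C@@H]1C(=O)OC | intermediate
22 | dimethyl (1S,4R,4aS,5R,8aR)-2,7-dihexadecyl-5-hydroxy-4-(hydroxymethyl)-1,4,4a,5,8,8a-hexahydronaphthalene-1,6-dicarboxylate | CCCCCCCCCCCCCCCCC1=C[C@@H](CO)[C@H]2[C@@H](O)C(C(=O)OC)=C(CCCCCCCCCCCCCCCC)C[C@H]2[C@@H]1C(=O)OC | intermediate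
23 | dimethyl (1S,4R,4aS,8aR)-4-formyl-2,7-dihexadecyl-5-oxo-1,4,4a,5,8,8a-hexahydronaphthalene-1,6-dicarboxylate | CCCCCCCCCCCCCCCCC1=C[C@@H](C=O)[C@H]2C(=O)C(C(=O)OC)=C(CCCCCCCCCCCCCCCC)C[C@H]2[C@@H]1C(=O)OC | intermediate
24 | (1S,4R,4aS,8aR)-2,7-dihexadecyl-1,6-bis(methoxycarbonyl)-5-oxo-1,4,4a,5,8,8a-hexahydronaphthalene-4-carboxylic acid | CCCCCCCCCCCCCCCCC1=C[C@@H](C(=O)O)[C@H]2C(=O)C(C(=O)OC)=C(CCCCCCCCCCCCCCCC)C[C@H]2[C@@H]1C(=O)OC | intermediate
25 | trimethyl (1S,4R,4aS,8aR)-2,7-dihexadecyl-5-oxo-1,4,4a,5,8,8a-hexahydronaphthalene-1,4,6-tricarboxylate (CNP0149813.1) | CCCCCCCCCCCCCCCCC1=C[C@@H](C(=O)OC)[C@H]2C(=O)C(C(=O)OC)=C(CCCCCCCCCCCCCCCC)C[C@H]2[C@@H]1C(=O)OC | target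

## Step count and least certain steps

Total step count: 15. Longest linear sequence: 13 steps (steps 3 to 15, from 2 and 6); the quinone arm (steps 1 and 2) joins at step 7.

Step 7 (key step). The most likely failures are protodesilylation of the silyl dienol ether by the strongly acidic catalyst before cycloaddition, and weak facial discrimination, because the C6 ester makes 13 a less nucleophilic diene than those usually paired with this catalyst. The fallback gives up catalytic enantiocontrol. From 5 and 13, an achiral and milder Lewis acid that binds the same C4 carbonyl (BF3·OEt2 or ZnCl2, CH2Cl2, −78 °C) should give the same regio- and endo-isomer as a racemate, that is 14 together with its antipode, the (4aS,5S,8aS)-adduct F1. The two would be separated by preparative chromatography on a polysaccharide carbamate chiral stationary phase, and the route is rejoined at 14.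

Step 9. The most likely failures are amine-induced loss of the C5 silyloxy group through the C4 enolate at 50 °C (followed by aromatisation), and an incomplete alkene shift or an unfavourable epimer ratio at C1, since this centre rests on a thermodynamic preference that has been argued, not shown. The fallback brings in the C1 carbon at the aldehyde level without amine. From 16, reductive carbonylation (Pd(PPh3)4, CO, Bu3SnH, THF, 50 °C) would give the C1 enal F3. On silica gel this should tautomerise to the γ-formyl enone F4, whose C1 hydrogen is still more acidic and equilibrates without added base. Pinnick oxidation would give the C1 carboxylic acid F5, and methylation with TMSCHN2 returns to 18.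

Step 8. The most likely failures are 1,2-attack of the hydride at the C4 carbonyl, and proton shuffling of the potassium enolate toward C3 or C4a before trapping, the latter leading to loss of silanol. The fallback separates reduction and triflation under neutral conditions. From 14, rhodium-catalysed 1,4-hydrosilylation (RhCl(PPh3)3, Et3SiH, toluene, 50 °C) should place hydrogen on C3 and silicon on the C1 oxygen and give the isolable triethylsilyl enol ether F2. Fluoride-mediated exchange (CsF, PhNTf2, DME) would turn F2 into 16.

Step 13. The most likely failures are incomplete activation of the hindered C5 hydroxyl, so that the first-formed C4 aldehyde is captured as a lactol and oxidised on to a γ-lactone, and amine-mediated epimerisation of the C4 aldehyde. The fallback changes the order of the oxidations. From 21, TEMPO and PhI(OAc)2 in wet MeCN would oxidise the primary alcohol to the C4 acid silyl ether F6 while C5 is still protected. TMSCHN2 would give the triester silyl ether F7, HF·pyridine the hydroxy triester F8, and Dess–Martin periodinane (NaHCO3, CH2Cl2) would then give 25 directly. This order is held in reserve because F8 has its C5 hydroxyl cis to the C4 ester and may lactonise before it is oxidised.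

## Further compounds

F1 | step 7 | methyl (4aS,5S,8aS)-5-[(tert-butyldimethylsilyl)oxy]-2,7-dihexadecyl-1,4-dioxo-1,4,4a,5,8,8a-hexahydronaphthalene-6-carboxylate (antipode of 14) | CCCCCCCCCCCCCCCCC1=CC(=O)[C@@H]2[C@H](O[Si](C)(C)C(C)(C)C)C(C(=O)OC)=C(CCCCCCCCCCCCCCCC)C[C@@H]2C1=O
F2 | step 8 | methyl 5-[(tert-butyldimethylsilyl)oxy]-2,7-dihexadecyl-4-oxo-1-[(triethylsilyl)oxy]-3,4,4a,5,8,8a-hexahydronaphthalene-6-carboxylate (C1=C2 silyl enol ether, configuration as in 16) | CCCCCCCCCCCCCCCCC=1CC(=O)[C@H]2[C@@H](O[Si](C)(C)C(C)(C)C)C(C(=O)OC)=C(CCCCCCCCCCCCCCCC)C[C@H]2C=1O[Si](CC)(CC)CC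
F3 | step 9 | methyl 5-[(tert-butyldimethylsilyl)oxy]-1-formyl-2,7-dihexadecyl-4-oxo-3,4,4a,5,8,8a-hexahydronaphthalene-6-carboxylate (C1=C2 enal, configuration as in 16) | CCCCCCCCCCCCCCCCC=1CC(=O)[C@H]2[C@@H](O[Si](C)(C)C(C)(C)C)C(C(=O)OC)=C(CCCCCCCCCCCCCCCC)C[C@H]2C=1C=O
F4 | step 9 | methyl 5-[(tert-butyldimethylsilyl)oxy]-1-formyl-2,7-dihexadecyl-4-oxo-1,4,4a,5,8,8a-hexahydronaphthalene-6-carboxylate (C2=C3 enone, formyl group cis to H8a, configuration as in 18) | CCCCCCCCCCCCCCCCC1=CC(=O)[C@H]2[C@@H](O[Si](C)(C)C(C)(C)C)C(C(=O)OC)=C(CCCCCCCCCCCCCCCC)C[C@H]2[C@@H]1C=O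
F5 | step 9 | 5-[(tert-butyldimethylsilyl)oxy]-2,7-dihexadecyl-6-(methoxycarbonyl)-4-oxo-1,4,4a,5,8,8a-hexahydronaphthalene-1-carboxylic acid (configuration as in 18) | CCCCCCCCCCCCCCCCC1=CC(=O)[C@H]2[C@@H](O[Si](C)(C)C(C)(C)C)C(C(=O)OC)=C(CCCCCCCCCCCCCCCC)C[C@H]2[C@@H]1C(=O)O
F6 | step 13 | 5-[(tert-butyldimethylsilyl)oxy]-2,7-dihexadecyl-1,6-bis(methoxycarbonyl)-1,4,4a,5,8,8a-hexahydronaphthalene-4-carboxylic acid (configuration as in 21) | CCCCCCCCCCCCCCCCC1=C[C@@H](C(=O)O)[C@H]2[C@@H](O[Si](C)(C)C(C)(C)C)C(C(=O)OC)=C(CCCCCCCCCCCCCCCC)C[C@H]2[C@@H]1C(=O)OC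
F7 | step 13 | trimethyl 5-[(tert-butyldimethylsilyl)oxy]-2,7-dihexadecyl-1,4,4a,5,8,8a-hexahydronaphthalene-1,4,6-tricarboxylate (configuration as in 21) | CCCCCCCCCCCCCCCCC1=C[C@@H](C(=O)OC)[C@H]2[C@@H](O[Si](C)(C)C(C)(C)C)C(C(=O)OC)=C(CCCCCCCCCCCCCCCC)C[C@H]2[C@@H]1C(=O)OC
F8 | step 13 | trimethyl 2,7-dihexadecyl-5-hydroxy-1,4,4a,5,8,8a-hexahydronaphthalene-1,4,6-tricarboxylate (C5 hydroxyl cis to the C4 ester, configuration as in 22) | CCCCCCCCCCCCCCCCC1=C[C@@H](C(=O)OC)[C@H]2[C@@H](O)C(C(=O)OC)=C(CCCCCCCCCCCCCCCC)C[C@H]2[C@@H]1C(=O)OC
A1 | alternative 1 | dimethyl 5-formyl-2-hexadecyl-6-[(2-hexadecyl-1,3-dioxolan-2-yl)methyl]cyclohex-2-ene-1,4-dicarboxylate (ring A aldehyde, ring carbons configured as C1, C4, C4a and C8a of the target) | CCCCCCCCCCCCCCCCC1=C[C@@H](C(=O)OC)[C@@H](C=O)[C@@H](CC2(CCCCCCCCCCCCCCCC)OCCO2)[C@@H]1C(=O)OC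
A2 | alternative 2 | dimethyl 5-[(tert-butyldimethylsilyl)oxy]-2,7-dihexadecyl-1,2,4a,5,8,8a-hexahydronaphthalene-1,4-dicarboxylate (cis-fused, C3=C4 enoate, C6 unsubstituted) | CCCCCCCCCCCCCCCC[C@H]1C=C(C(=O)OC)[C@H]2[C@H](O[Si](C)(C)C(C)(C)C)C=C(CCCCCCCCCCCCCCCC)C[C@H]2[C@@H]1C(=O)OC
A3 | alternative 3 | trimethyl 2,7-dihexadecyl-5-hydroxy-1,4,4a,5,8,8a-hexahydronaphthalene-1,4,6-tricarboxylate (C5 carbinol, C5 epimer of F8) | CCCCCCCCCCCCCCCCC1=C[C@@H](C(=O)OC)[C@H]2[C@H](O)C(C(=O)OC)=C(CCCCCCCCCCCCCCCC)C[C@H]2[C@@H]1C(=O)OC
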